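**Strategy.** The cyclohexane ring is traced back to a 4-methylcyclohex-3-enyl ring: C-4′ (Cl, CH3) and C-3′ (Br) mark a former alkene, and C-1′ carries the pyran carbon C-2, a former ketone. A catalytic enantioselective Diels–Alder reaction of isoprene with an enantiopure α′-silyloxy vinyl ketone that already holds C-2 to C-6 of the pyran, its gem-dimethyl groups and the C-3 oxygen therefore forms the C-1′–C-2′ and C-5′–C-6′ bonds, the ring and the C-1′ stereocentre in one operation. The C-3 stereocentre then directs C-2 (Felkin–Anh methyl addition), bromoetherification closes the pyran, and the ring alkene is converted to the trans-diequatorial bromochloride through a bromonium ion and a dyotropic halogen interchange.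

Key step: step 4

Remark: target locants are used for all intermediates (pyran O-1, C-2 to C-6; cyclohexane C-1′ to C-6′, C-1′ bonded to C-2); compounds 1, 2, 5, 8, the oxazaborolidine of step 4 and the ketone catalyst of step 8 are taken as commercial.

Remark: direct bromochlorination of the ring alkene would take the trans-diaxial, Markovnikov course and give the dihalide epimeric at C-3′ and C-4′ (Cl cis to the pyranyl group), which is why steps 8 to 11 are used instead.

Step 1
Reactants: 1 methyl (2R)-oxirane-2-carboxylate; 2 2-methylprop-1-enylmagnesium bromide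
Product: 3 methyl (2R)-2-hydroxy-5-methylhex-4-enoate
Conditions: CuI (10 mol %), THF, −78 → −30 °C; aq. NH4Cl
Reagents that add atoms: none
Why: Copper-catalysed Grignard opening of the epoxide (SN2 at the unsubstituted CH2, faster than addition to the ester at low temperature) leaves the C–O bond of the stereocentre untouched, so the (R) centre of 1 becomes C-3 of the target together with its oxygen.

Step 2
Reactants: 3 methyl (2R)-2-hydroxy-5-methylhex-4-enoate
Product: 4 methyl (2R)-2-[(tert-butyldimethylsilyl)oxy]-5-methylhex-4-enoate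
Conditions: TBSCl, imidazole, DMF, 20 °C
Reagents that add atoms: tert-butyldimethylsilyl chloride, CC(C)(C)[Si](C)(C)Cl
Why: Silyl ether formation protects the hydroxyl as a bulky, poorly chelating group, which the stereochemical course of step 5 needs, and touches no stereocentre.

Step 3
Reactants: 4 methyl (2R)-2-[(tert-butyldimethylsilyl)oxy]-5-methylhex-4-enoate; 5 vinylmagnesium bromide
Product: 7 (4R)-4-[(tert-butyldimethylsilyl)oxy]-7-methylocta-1,6-dien-3-one, via Weinreb amide 6 (not isolated)
Conditions: MeNH(OMe)·HCl, iPrMgCl, THF, −20 °C; then CH2=CHMgBr, −20 → 0 °C; poured into cold 1 M HCl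
Reagents that add atoms: N,O-dimethylhydroxylamine hydrochloride, CNOC.Cl (its N(OMe)Me group is held only in 6 and leaves again)
Why: Aminolysis of the ester by the magnesium amide gives the Weinreb amide, whose chelated tetrahedral adduct with the vinyl Grignard reagent collapses only on acidic work-up (Weinreb ketone synthesis), so the enone should form without over-addition and without epimerisation of the α-silyloxy centre.

Step 4
Reactants: 7 (4R)-4-[(tert-butyldimethylsilyl)oxy]-7-methylocta-1,6-dien-3-one; 8 isoprene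
Product: 9 (2R)-2-[(tert-butyldimethylsilyl)oxy]-5-methyl-1-[(1S)-4-methylcyclohex-3-en-1-yl]hex-4-en-1-one
Conditions: (R)-tetrahydro-1-(2-methylphenyl)-3,3-diphenyl-1H,3H-pyrrolo[1,2-c][1,3,2]oxazaborole (20 mol %), (CF3SO2)2NH (18 mol %), CH2Cl2, −78 → −40 °C
Reagents that add atoms: none
Why: The boron of the protonated oxazaborolidine binds the ketone lone pair on the vinyl side (α-C–H···O contact), one phenyl group of the catalyst covers one face of the s-trans enone, and isoprene adds to the open face in a concerted, asynchronous [4+2] cycloaddition. The closest known reaction type is the enantioselective Diels–Alder reaction of acyclic enones and acrylates with butadiene or isoprene under triflimide-activated chiral oxazaborolidines. The cyclohexene ring is closed by an intermolecular suprafacial–suprafacial [4+2] cycloaddition that forms the C-1′–C-2′ and C-5′–C-6′ bonds together and leaves the C-3′=C-4′ alkene for the later halogenation. The only new stereocentre, C-1′, is set as (S) by the catalyst (reagent control, the (R)-catalyst being the enantiomer whose open face corresponds to (S) in the accepted pre-transition-state model), while the silyloxy centre, insulated by the carbonyl group, should add at most a small bias. The step needs para regioselectivity, secured by the larger HOMO coefficient at C-1 of isoprene meeting the β-carbon of the Lewis-acid-bound enone, and chemoselectivity, secured because the electron-rich prenyl alkene is no dienophile and the silyl ether survives at −78 °C.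

Step 5
Reactants: 9 (2R)-2-[(tert-butyldimethylsilyl)oxy]-5-methyl-1-[(1S)-4-methylcyclohex-3-en-1-yl]hex-4-en-1-one
Product: 10 (2R,3R)-3-[(tert-butyldimethylsilyl)oxy]-6-methyl-2-[(1S)-4-methylcyclohex-3-en-1-yl]hept-5-en-2-ol
Conditions: MeLi, Et2O–THF, −78 °C; aq. NH4Cl at −78 °C
Reagents that add atoms: methyllithium, [Li]C
Why: Felkin–Anh addition to the α-silyloxy ketone, in which the non-chelating silyloxy group lies anti to the incoming methyl group and the nucleophile passes the C-3 hydrogen, should set C-2 as (R) under 1,2-induction from C-3, and fast addition at −78 °C should outrun enolisation towards C-1′.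

Step 6
Reactants: 10 (2R,3R)-3-[(tert-butyldimethylsilyl)oxy]-6-methyl-2-[(1S)-4-methylcyclohex-3-en-1-yl]hept-5-en-2-ol
Product: 12 (2R,3R)-2-hydroxy-6-methyl-2-[(1S)-4-methylcyclohex-3-en-1-yl]hept-5-en-3-yl acetate, via diol 11 (not isolated)
Conditions: Bu4NF, THF, 0 → 20 °C; then Ac2O, Et3N, 4-(dimethylamino)pyridine (10 mol %), 20 °C
Reagents that add atoms: acetic anhydride, CC(=O)OC(C)=O
Why: Fluoride cleaves the Si–O bond and the freed secondary oxygen is acetylated in the same flask (nucleophile-catalysed acylation), the tertiary C-2 hydroxyl being too hindered to react, and no stereocentre is touched.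

Step 7
Reactants: 12 (2R,3R)-2-hydroxy-6-methyl-2-[(1S)-4-methylcyclohex-3-en-1-yl]hept-5-en-3-yl acetate
Product: 13 (2R,3R,5R)-5-bromo-2,6,6-trimethyl-2-[(1S)-4-methylcyclohex-3-en-1-yl]oxan-3-yl acetate
Conditions: NBS, CH2Cl2, −20 → 0 °C, dark
Reagents that add atoms: N-bromosuccinimide, O=C1CCC(=O)N1Br
Why: Bromoetherification, in which the C-2 hydroxyl opens the bromonium ion of the prenyl alkene at its tertiary carbon C-6 (6-endo, Markovnikov, anti addition) through a chair with Br and the cyclohexenyl group equatorial and the C-2 methyl and C-3 acetate axial, should set C-5 as (R) under substrate control, while the ring alkene has no nucleophile in easy reach and its bromonium ion should revert.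

Step 8
Reactants: 13 (2R,3R,5R)-5-bromo-2,6,6-trimethyl-2-[(1S)-4-methylcyclohex-3-en-1-yl]oxan-3-yl acetate
Product: 14 (2R,3R,5R)-5-bromo-2,6,6-trimethyl-2-[(1S,4S,6R)-1-methyl-7-oxabicyclo[4.1.0]heptan-4-yl]oxan-3-yl acetate
Conditions: 1,2:4,5-di-O-isopropylidene-β-D-erythro-2,3-hexodiulo-2,6-pyranose (30 mol %), KHSO5, K2CO3, Bu4NHSO4 (cat.), MeCN–CH2(OMe)2–aq. Na2B4O7 buffer, 0 °C
Reagents that add atoms: potassium peroxymonosulfate, [K+].[O-]S(=O)(=O)OO
Why: Shi epoxidation, in which the chiral dioxirane from the D-fructose-derived ketone selects the face of the trisubstituted ring alkene by reagent control (the sense known for 1-substituted cyclohexenes), should place the oxygen trans to the equatorial pyranyl group at C-1′, a face that the substrate alone would not differentiate.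

Step 9
Reactants: 14 (2R,3R,5R)-5-bromo-2,6,6-trimethyl-2-[(1S,4S,6R)-1-methyl-7-oxabicyclo[4.1.0]heptan-4-yl]oxan-3-yl acetate
Product: 15 (2R,3R,5R)-5-bromo-2-[(1S,3R,4R)-4-bromo-3-hydroxy-4-methylcyclohexyl]-2,6,6-trimethyloxan-3-yl acetate
Conditions: 48 % aq. HBr, CHCl3, 0 °C
Reagents that add atoms: hydrogen bromide, Br
Why: Acid-mediated epoxide opening by bromide at the tertiary carbon C-4′ with inversion, in the trans-diaxial mode (Fürst–Plattner rule) that for this epoxide face coincides with the Markovnikov preference, should give the axial tertiary bromide cis to the pyranyl group and the axial C-3′ alcohol.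

Step 10
Reactants: 15 (2R,3R,5R)-5-bromo-2-[(1S,3R,4R)-4-bromo-3-hydroxy-4-methylcyclohexyl]-2,6,6-trimethyloxan-3-yl acetate
Product: 16 (2R,3R,5R)-5-bromo-2-[(1S,3R,4R)-4-bromo-3-chloro-4-methylcyclohexyl]-2,6,6-trimethyloxan-3-yl acetate
Conditions: SOCl2, DMF (cat.), CH2Cl2, 0 → 20 °C
Reagents that add atoms: thionyl chloride, O=S(Cl)Cl
Why: Deoxychlorination with neighbouring-group participation, in which the axial bromine anti-periplanar to the chlorosulfite displaces it to give the bromonium ion on the face cis to the pyranyl group and chloride opens this ion trans-diaxially at C-3′ (overall retention), should give 16, while any Markovnikov opening at C-4′ gives the target 17 directly and is carried along.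

Step 11
Reactants: 16 (2R,3R,5R)-5-bromo-2-[(1S,3R,4R)-4-bromo-3-chloro-4-methylcyclohexyl]-2,6,6-trimethyloxan-3-yl acetate
Product: 17 8-acetylcaespitol, (2R,3R,5R)-5-bromo-2-[(1S,3S,4S)-3-bromo-4-chloro-4-methylcyclohexyl]-2,6,6-trimethyloxan-3-yl acetate
Conditions: chlorobenzene, 130 °C, sealed tube
Reagents that add atoms: none
Why: Thermal diaxial-to-diequatorial rearrangement of a vicinal dihalide (dyotropic 1,2-interchange with inversion at both carbons) moves Br to C-3′ and Cl to C-4′ on the faces they already occupy and should be driven towards 17 by the preference of chlorine for the tertiary carbon and the loss of two axial carbon–halogen bonds, unchanged 16 being separated and resubjected.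

**Compound list**

1 | methyl (2R)-oxirane-2-carboxylate | COC(=O)[C@H]1CO1 | starting material
2 | 2-methylprop-1-enylmagnesium bromide | CC(C)=C[Mg]Br | starting material
3 | methyl (2R)-2-hydroxy-5-methylhex-4-enoate | O[C@H](CC=C(C)C)C(=O)OC | intermediate
4 | methyl (2R)-2-[(tert-butyldimethylsilyl)oxy]-5-methylhex-4-enoate | CC(C)(C)[Si](C)(C)O[C@H](CC=C(C)C)C(=O)OC | intermediate
5 | vinylmagnesium bromide | C=C[Mg]Br | starting material
6 | (2R)-2-[(tert-butyldimethylsilyl)oxy]-N-methoxy-N,5-dimethylhex-4-enamide (Weinreb amide, not isolated) | CC(C)(C)[Si](C)(C)O[C@H](CC=C(C)C)C(=O)N(C)OC | intermediate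
7 | (4R)-4-[(tert-butyldimethylsilyl)oxy]-7-methylocta-1,6-dien-3-one | CC(C)(C)[Si](C)(C)O[C@H](CC=C(C)C)C(=O)C=C | intermediate
8 | isoprene (2-methylbuta-1,3-diene) | CC(=C)C=C | starting material
9 | (2R)-2-[(tert-butyldimethylsilyl)oxy]-5-methyl-1-[(1S)-4-methylcyclohex-3-en-1-yl]hex-4-en-1-one | CC(C)(C)[Si](C)(C)O[C@H](CC=C(C)C)C(=O)[C@H]1CCC(C)=CC1 | intermediate
10 | (2R,3R)-3-[(tert-butyldimethylsilyl)oxy]-6-methyl-2-[(1S)-4-methylcyclohex-3-en-1-yl]hept-5-en-2-ol | CC(C)(C)[Si](C)(C)O[C@H](CC=C(C)C)[C@](C)(O)[C@H]1CCC(C)=CC1 | intermediate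
11 | (2R,3R)-6-methyl-2-[(1S)-4-methylcyclohex-3-en-1-yl]hept-5-ene-2,3-diol (not isolated) | O[C@H](CC=C(C)C)[C@](C)(O)[C@H]1CCC(C)=CC1 | intermediate
12 | (2R,3R)-2-hydroxy-6-methyl-2-[(1S)-4-methylcyclohex-3-en-1-yl]hept-5-en-3-yl acetate | CC(=O)O[C@H](CC=C(C)C)[C@](C)(O)[C@H]1CCC(C)=CC1 | intermediate
13 | (2R,3R,5R)-5-bromo-2,6,6-trimethyl-2-[(1S)-4-methylcyclohex-3-en-1-yl]oxan-3-yl acetate | CC(=O)O[C@@H]1C[C@@H](Br)C(C)(C)O[C@]1(C)[C@H]1CCC(C)=CC1 | intermediate
14 | (2R,3R,5R)-5-bromo-2,6,6-trimethyl-2-[(1S,4S,6R)-1-methyl-7-oxabicyclo[4.1.0]heptan-4-yl]oxan-3-yl acetate (epoxide oxygen trans to the pyranyl group) | CC(=O)O[C@@H]1C[C@@H](Br)C(C)(C)O[C@]1(C)[C@H]1CC[C@]2(C)O[C@@H]2C1 | intermediate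
15 | (2R,3R,5R)-5-bromo-2-[(1S,3R,4R)-4-bromo-3-hydroxy-4-methylcyclohexyl]-2,6,6-trimethyloxan-3-yl acetate (Br and OH trans-diaxial) | CC(=O)O[C@@H]1C[C@@H](Br)C(C)(C)O[C@]1(C)[C@H]1CC[C@@](C)(Br)[C@H](O)C1 | intermediate
16 | (2R,3R,5R)-5-bromo-2-[(1S,3R,4R)-4-bromo-3-chloro-4-methylcyclohexyl]-2,6,6-trimethyloxan-3-yl acetate (Br and Cl trans-diaxial) | CC(=O)O[C@@H]1C[C@@H](Br)C(C)(C)O[C@]1(C)[C@H]1CC[C@@](C)(Br)[C@H](Cl)C1 | intermediate
17 | 8-acetylcaespitol, (2R,3R,5R)-5-bromo-2-[(1S,3S,4S)-3-bromo-4-chloro-4-methylcyclohexyl]-2,6,6-trimethyloxan-3-yl acetate | CC(=O)O[C@@H]1C[C@@H](Br)C(C)(C)O[C@]1(C)[C@H]1CC[C@](C)(Cl)[C@@H](Br)C1 | target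

**Step count and risks**

Total step count: 11. Longest linear sequence: 11 steps (1 to 17); 2, 5 and 8 enter as purchased reagents.

The three steps most likely to fail:

Step 7. The bromonium ion of the prenyl alkene may be opened at C-5 (5-exo closure to a tetrahydrofuran carrying a tertiary bromide) instead of at C-6, and bromonium formation at the ring alkene with capture by the C-2 hydroxyl across the ring may compete. The fallback sets out from 12 and replaces the halonium closure by a mercuricyclisation. Hg(OCOCF3)2 in MeNO2 at −20 °C, then aqueous KBr, is a reversible, thermodynamically controlled alkoxymercuration that favours the six-membered ether with the metal on the secondary carbon (anti addition through the same chair). It should give (2R,3R,5R)-5-(bromomercurio)-2,6,6-trimethyl-2-[(1S)-4-methylcyclohex-3-en-1-yl]oxan-3-yl acetate F1. Bromodemercuration with Br2 in pyridine at −40 °C under air cleaves the C–Hg bond from the front side with retention, and the pyridine–bromine complex should spare the trisubstituted ring alkene at this temperature. The fallback comes back to the route at 13.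

Step 10. The tertiary bromide of 15 may be lost (ionisation, elimination of HBr or collapse back to the epoxide) before or while the neighbouring hydroxyl is activated. The fallback sets out from 13, bypasses 14 and 15, and introduces chlorine by SN2 opening of an epoxide and the tertiary bromide last. NBS in aqueous acetone at 0 °C (bromohydrin formation, trans-diaxial and Markovnikov, water entering at C-4′ cis to the pyranyl group) should give (2R,3R,5R)-5-bromo-2-[(1S,3R,4R)-3-bromo-4-hydroxy-4-methylcyclohexyl]-2,6,6-trimethyloxan-3-yl acetate F2. Cs2CO3 in MeCN closes it to (2R,3R,5R)-5-bromo-2,6,6-trimethyl-2-[(1R,4S,6S)-1-methyl-7-oxabicyclo[4.1.0]heptan-4-yl]oxan-3-yl acetate F3, the epoxide with oxygen cis to the pyranyl group. Concentrated aqueous HCl in CHCl3 at 0 °C opens this epoxide trans-diaxially, which for this face means at the secondary carbon C-3′, to (2R,3R,5R)-5-bromo-2-[(1S,3R,4R)-3-chloro-4-hydroxy-4-methylcyclohexyl]-2,6,6-trimethyloxan-3-yl acetate F4. HBr in CH2Cl2 at −20 °C ionises the tertiary alcohol, and bromide should enter anti to the axial chlorine with retention. The fallback comes back to the route at 16, from which step 11 follows.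

Step 5. The methyl addition may show insufficient facial selectivity (a chelated pathway gives the C-2 epimer), or the hindered ketone may enolise. The fallback sets out from 9 and builds the tertiary carbinol by hydroxyl-directed epoxidation instead of carbonyl addition. Methylenation under non-basic conditions (Zn, CH2Br2, TiCl4, THF–CH2Cl2) gives tert-butyl(dimethyl){[(3R)-6-methyl-2-[(1S)-4-methylcyclohex-3-en-1-yl]hepta-1,5-dien-3-yl]oxy}silane F5. Bu4NF in THF gives (3R)-6-methyl-2-[(1S)-4-methylcyclohex-3-en-1-yl]hepta-1,5-dien-3-ol F6. Epoxidation with VO(acac)2 (5 mol %) and tBuOOH in CH2Cl2 at 0 °C is directed by the allylic hydroxyl; the carbinol hydrogen eclipses the cyclohexenyl group to avoid 1,2-allylic strain, which should give the erythro epoxy alcohol (1R)-4-methyl-1-{(2S)-2-[(1S)-4-methylcyclohex-3-en-1-yl]oxiran-2-yl}pent-3-en-1-ol F7. LiAlH4 in THF at 0 °C delivers hydride to the epoxide CH2. The fallback comes back to the route at diol 11, which is acetylated as in the second half of step 6 to give 12.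

**Further compounds**

F1 | step 7 | (2R,3R,5R)-5-(bromomercurio)-2,6,6-trimethyl-2-[(1S)-4-methylcyclohex-3-en-1-yl]oxan-3-yl acetate | CC(=O)O[C@@H]1C[C@@H]([Hg]Br)C(C)(C)O[C@]1(C)[C@H]1CCC(C)=CC1
F2 | step 10 | (2R,3R,5R)-5-bromo-2-[(1S,3R,4R)-3-bromo-4-hydroxy-4-methylcyclohexyl]-2,6,6-trimethyloxan-3-yl acetate | CC(=O)O[C@@H]1C[C@@H](Br)C(C)(C)O[C@]1(C)[C@H]1CC[C@@](C)(O)[C@H](Br)C1
F3 | step 10 | (2R,3R,5R)-5-bromo-2,6,6-trimethyl-2-[(1R,4S,6S)-1-methyl-7-oxabicyclo[4.1.0]heptan-4-yl]oxan-3-yl acetate | CC(=O)O[C@@H]1C[C@@H](Br)C(C)(C)O[C@]1(C)[C@H]1CC[C@@]2(C)O[C@H]2C1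
F4 | step 10 | (2R,3R,5R)-5-bromo-2-[(1S,3R,4R)-3-chloro-4-hydroxy-4-methylcyclohexyl]-2,6,6-trimethyloxan-3-yl acetate | CC(=O)O[C@@H]1C[C@@H](Br)C(C)(C)O[C@]1(C)[C@H]1CC[C@@](C)(O)[C@H](Cl)C1
F5 | step 5 | tert-butyl(dimethyl){[(3R)-6-methyl-2-[(1S)-4-methylcyclohex-3-en-1-yl]hepta-1,5-dien-3-yl]oxy}silane | CC(C)(C)[Si](C)(C)O[C@H](CC=C(C)C)C(=C)[C@H]1CCC(C)=CC1
F6 | step 5 | (3R)-6-methyl-2-[(1S)-4-methylcyclohex-3-en-1-yl]hepta-1,5-dien-3-ol | O[C@H](CC=C(C)C)C(=C)[C@H]1CCC(C)=CC1
F7 | step 5 | (1R)-4-methyl-1-{(2S)-2-[(1S)-4-methylcyclohex-3-en-1-yl]oxiran-2-yl}pent-3-en-1-ol | O[C@H](CC=C(C)C)[C@@]2(CO2)[C@H]1CCC(C)=CC1
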